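Retrosynthesis first cuts the two O1–C6 ether bonds of the tetrahydropyrans, then the two C2–C3 bonds. This leaves two identical cyclopentanes and one ten-carbon (Z,Z)-diene, as the C2 symmetry suggests.
Enabling feature: in each pyran ring, C2 is a carbinol carbon between ring methylene C3 and cyclopentane carbon C2', and it stands 1,3 to the C1' hydroxyl. It can therefore be carried as the 2-carbon of a 1,3-dithiane (an acyl anion) and reduced later under the control of that hydroxyl.
Forward order: the cyclopentane closes by a carbonyl-ene reaction, the three fragments are joined by twofold dithiane alkylation (no ring formed), and both pyran rings close last by alkoxide attack on allylic chlorides.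
Stereochemistry: C2' comes from lipase desymmetrisation of a prochiral 1,3-diol. C1' and C5' follow from the ene transition state relative to C2'. C2 comes from a boron-chelate 1,3-syn reduction, and both alkenes from chair Johnson–Claisen transition states.

Key step: step 16

Assumption: the lipase acetylates the pro-R hydroxymethyl group of the prochiral diol, as the empirical size rule for lipase acylation of primary alcohols predicts when the alkenyl chain is the large substituent. The sense is to be confirmed by Mosher ester analysis.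

**Part A – cyclopentyl dithiane**

Step 1
Reactants: 1 diethyl malonate; 2 5-bromo-2-methylpent-2-ene
Product: 3 diethyl 2-(4-methylpent-3-en-1-yl)malonate
Conditions: NaH, THF/DMF, 0 → 60 °C (slight excess of 1)
Reagents that add atoms: none
Why: Malonic ester alkylation, in which the sodium enolate displaces the primary bromide by SN2 and the excess of 1 suppresses dialkylation.

Step 2
Reactants: 3 diethyl 2-(4-methylpent-3-en-1-yl)malonate
Product: 4 2-(4-methylpent-3-en-1-yl)propane-1,3-diol
Conditions: LiAlH4, THF, 0 °C → rt; aq. NaOH work-up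
Reagents that add atoms: none
Why: Exhaustive hydride reduction of both esters should give the prochiral 2-substituted propane-1,3-diol without touching the trisubstituted alkene.

Step 3
Reactants: 4 2-(4-methylpent-3-en-1-yl)propane-1,3-diol
Product: 5 (R)-2-(hydroxymethyl)-6-methylhept-5-en-1-yl acetate
Conditions: Burkholderia cepacia lipase (immobilised), vinyl acetate, i-Pr2O, rt
Reagents that add atoms: vinyl acetate, C=COC(C)=O
Why: Enzymatic desymmetrisation by irreversible transesterification, a known reaction class for 2-substituted propane-1,3-diols, should acetylate only the pro-R arm and so set the future C2' centre, while further acetylation of the minor enantiomer to the diacetate should sharpen the enantiopurity.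

Step 4
Reactants: 5 (R)-2-(hydroxymethyl)-6-methylhept-5-en-1-yl acetate
Product: 6 (S)-2-formyl-6-methylhept-5-en-1-yl acetate
Conditions: DMP, NaHCO3, CH2Cl2, 0 °C; used crude
Reagents that add atoms: none
Why: Buffered Dess–Martin oxidation is neutral enough to give the β-acetoxy aldehyde without enolisation, acetyl migration or loss of acetic acid if the product is carried on at once.

Step 5
Reactants: 6 (S)-2-formyl-6-methylhept-5-en-1-yl acetate; 7 propane-1,3-dithiol
Product: 8 (S)-2-(1,3-dithian-2-yl)-6-methylhept-5-en-1-yl acetate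
Conditions: BF3·OEt2 (cat.), CH2Cl2, −40 °C (7 premixed with 6)
Reagents that add atoms: none
Why: In this Lewis-acid dithioacetalisation, hemithioacetal formation with the premixed dithiol should outrun ene closure and enolisation at low temperature, so the aldehyde carbon (future pyran C2) becomes the dithiane carbon with the stereocentre intact.

Step 6
Reactants: 8 (S)-2-(1,3-dithian-2-yl)-6-methylhept-5-en-1-yl acetate
Product: 9 (S)-2-(1,3-dithian-2-yl)-6-methylhept-5-en-1-ol
Conditions: K2CO3 (cat.), MeOH, rt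
Reagents that add atoms: none
Why: Base-catalysed methanolysis (transesterification) removes the acetate under conditions to which dithiane and alkene are inert.

Step 7
Reactants: 9 (S)-2-(1,3-dithian-2-yl)-6-methylhept-5-en-1-ol
Product: 10 (S)-2-(1,3-dithian-2-yl)-6-methylhept-5-enal
Conditions: DMP, NaHCO3, CH2Cl2, 0 °C; short silica plug, used at once
Reagents that add atoms: none
Why: Dess–Martin oxidation tolerates thioacetal sulfur and, being non-basic, should deliver the configurationally labile α-dithianyl aldehyde without racemisation.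

Step 8
Reactants: 10 (S)-2-(1,3-dithian-2-yl)-6-methylhept-5-enal
Product: 11 (1S,2S,5R)-2-(1,3-dithian-2-yl)-5-(prop-1-en-2-yl)cyclopentan-1-ol
Conditions: Me2AlCl (1.5 equiv), CH2Cl2, −78 → −20 °C; aq. work-up
Reagents that add atoms: none
Why: In this type I intramolecular carbonyl-ene reaction the aluminium-bound aldehyde is attacked by the trisubstituted alkene through a cis-fused bicyclic transition state that passes a methyl hydrogen to oxygen and places OH and isopropenyl cis, while the bulky dithianyl group sits pseudo-equatorial and trans to the metal-bound oxygen, so C1' and C5' follow from C2'.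

Step 9
Reactants: 11 (1S,2S,5R)-2-(1,3-dithian-2-yl)-5-(prop-1-en-2-yl)cyclopentan-1-ol
Product: 12 tert-butyl{[(1S,2S,5R)-2-(1,3-dithian-2-yl)-5-(prop-1-en-2-yl)cyclopentyl]oxy}dimethylsilane
Conditions: TBSOTf, 2,6-lutidine, CH2Cl2, 0 °C
Reagents that add atoms: tert-butyldimethylsilyl triflate, CC(C)(C)[Si](C)(C)OS(=O)(=O)C(F)(F)F
Why: Silylation with the triflate/lutidine pair overcomes the hindrance of the doubly flanked secondary alcohol and removes the only acidic proton before metalation.

**Part B – (Z,Z)-diiodide**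

Step 10
Reactants: 13 2-bromoprop-2-en-1-ol
Product: 14 [(2-bromoprop-2-en-1-yl)oxy](tert-butyl)dimethylsilane
Conditions: TBSCl, imidazole, CH2Cl2, rt
Reagents that add atoms: tert-butyldimethylsilyl chloride, CC(C)(C)[Si](C)(C)Cl
Why: Imidazole-promoted silylation of an unhindered primary allylic alcohol is routine.

Step 11
Reactants: 15 2,5-dimethoxytetrahydrofuran
Product: 16 succinaldehyde
Conditions: H2O, 90 °C; distillation, used fresh
Reagents that add atoms: water, O
Why: Hydrolysis of the cyclic bis-acetal in hot water releases the dialdehyde, which is distilled and used directly because it oligomerises on storage.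

Step 12
Reactants: 14 [(2-bromoprop-2-en-1-yl)oxy](tert-butyl)dimethylsilane (2 equiv); 16 succinaldehyde
Product: 18 2,7-bis{[(tert-butyldimethylsilyl)oxy]methyl}octa-1,7-diene-3,6-diol (dl/meso mixture), via vinyllithium 17 (not isolated)
Conditions: 14 (2.3 equiv), t-BuLi (4.6 equiv), Et2O, −78 °C; then 16, −78 °C; H2O
Reagents that add atoms: none
Why: Bromine–lithium exchange and twofold 1,2-addition, where at −78 °C the vinyllithium should add faster than it migrates silicon from O to C or enolises the aldehyde, and the diastereomer mixture is irrelevant because both carbinol centres vanish in the next step.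

Step 13
Reactants: 18 2,7-bis{[(tert-butyldimethylsilyl)oxy]methyl}octa-1,7-diene-3,6-diol; 19 triethyl orthoacetate
Product: 21 diethyl (4Z,8Z)-4,9-bis{[(tert-butyldimethylsilyl)oxy]methyl}dodeca-4,8-dienedioate, via bis(ketene acetal) 20 (not isolated)
Conditions: 19 (excess), EtCO2H (cat.), 140 °C, EtOH distilled off
Reagents that add atoms: none
Why: In this twofold Johnson–Claisen rearrangement the carbinol substituent lies equatorial in each chair transition state to avoid the 1,3-diaxial clash with the ethoxy group, so each new CH2CH2CO2Et arm ends trans to the central chain and each CH2OTBS group cis to it (Z,Z).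

Step 14
Reactants: 21 diethyl (4Z,8Z)-4,9-bis{[(tert-butyldimethylsilyl)oxy]methyl}dodeca-4,8-dienedioate
Product: 22 (4Z,8Z)-4,9-bis{[(tert-butyldimethylsilyl)oxy]methyl}dodeca-4,8-dienedioic acid
Conditions: LiOH, THF/MeOH/H2O, rt; then 1 M HCl to pH 4, 0 °C
Reagents that add atoms: lithium hydroxide, [Li+].[OH-]
Why: Saponification of unhindered ethyl esters proceeds at room temperature, and the primary silyl ethers survive both the base and the brief mild acidification.

Step 15
Reactants: 22 (4Z,8Z)-4,9-bis{[(tert-butyldimethylsilyl)oxy]methyl}dodeca-4,8-dienedioic acid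
Product: 24 (3Z,7Z)-1,10-diiodo-3,8-bis{[(tert-butyldimethylsilyl)oxy]methyl}deca-3,7-diene, via bis(thiohydroxamate ester) 23 (not isolated)
Conditions: 1-hydroxypyridine-2(1H)-thione, DCC, DMAP (cat.), CH2Cl2, 0 °C, dark; then CHI3, cyclohexene, W lamp, reflux
Reagents that add atoms: iodoform, IC(I)I
Why: In this Barton decarboxylative iodination the thiohydroxamate esters fragment in a radical chain to primary homoallyl radicals that take iodine from iodoform far faster than they can close to cyclopropylcarbinyl radicals, so each end loses one carbon with the alkene geometry kept, and cyclohexene scavenges any iodine formed.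

**Part C – union and endgame**

Step 16
Reactants: 12 tert-butyl{[(1S,2S,5R)-2-(1,3-dithian-2-yl)-5-(prop-1-en-2-yl)cyclopentyl]oxy}dimethylsilane (2 equiv); 24 (3Z,7Z)-1,10-diiodo-3,8-bis{[(tert-butyldimethylsilyl)oxy]methyl}deca-3,7-diene
Product: 26 (3Z,7Z)-1,10-bis{2-[(1S,2S,3R)-2-(tert-butyldimethylsilyloxy)-3-(prop-1-en-2-yl)cyclopentyl]-1,3-dithian-2-yl}-3,8-bis(tert-butyldimethylsilyloxymethyl)deca-3,7-diene, via lithiodithiane 25 (not isolated)
Conditions: 12 (2.3 equiv), t-BuLi (2.3 equiv), THF/HMPA 10:1, −78 °C, 1 h; then 24 (1 equiv), −78 → −30 °C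
Reagents that add atoms: none
Why: t-BuLi removes the proton between the two sulfur atoms of 12 to give the sulfur-stabilised carbanion 25, an acyl-anion equivalent of pyran C2, which displaces iodide from each CH2I terminus of 24 by SN2 so that the two C2–C3 bonds arise in one operation. The closest known reaction type is the Corey–Seebach alkylation of 2-alkyl-2-lithio-1,3-dithianes with primary iodides, in the t-BuLi/HMPA variant used for α-branched, γ-silyloxy dithianes. The step closes no ring and creates no stereocentre; C2', next to the carbanion, keeps its hydrogen and configuration, and the alkene geometry is not involved. The selectivity needed is substitution over E2 at the homoallylic iodide, whose C4 hydrogens are allylic, and a soft charge-delocalised nucleophile, iodide on an unbranched primary carbon, solvent-separated ion pairs and low temperature all favour SN2. The silyl group should stay on oxygen because the 1,4-Brook equilibrium lies on the side of silyl ether plus dithiane anion, and no leaving group sits β to the carbanion. The slight excess of 25 drives the second alkylation, and unreacted 12 is recoverable.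

Step 17
Reactants: 26 the tetrasilylated bis(dithiane)
Product: 27 (3Z,7Z)-1,10-bis{2-[(1S,2S,3R)-2-hydroxy-3-(prop-1-en-2-yl)cyclopentyl]-1,3-dithian-2-yl}-3,8-bis(hydroxymethyl)deca-3,7-diene
Conditions: TBAF, THF, rt → 45 °C
Reagents that add atoms: none
Why: Fluoride desilylation is run while C2 is still masked as the dithiane, so that no β-hydroxy ketone meets the basic fluoride source needed for the hindered C1' silyl ether.

Step 18
Reactants: 27 the tetraol bis(dithiane)
Product: 28 (4Z,8Z)-1,12-bis[(1S,2S,3R)-2-hydroxy-3-(prop-1-en-2-yl)cyclopentyl]-4,9-bis(hydroxymethyl)dodeca-4,8-diene-1,12-dione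
Conditions: MeI, CaCO3, MeCN/H2O 9:1, 40 °C
Reagents that add atoms: water, O
Why: In this alkylative dithiane hydrolysis S-methylation makes sulfur a leaving group and water captures the thionium ion, a near-neutral process that spares all four alkenes and leaves C2' in its more stable trans arrangement.

Step 19
Reactants: 28 the bis(β-hydroxy ketone) diol
Product: 30 (4Z,8Z)-4,9-bis(chloromethyl)-1,12-bis[(1S,2S,3R)-2-hydroxy-3-(prop-1-en-2-yl)cyclopentyl]dodeca-4,8-diene-1,12-dione, via bis(mesylate) 29 (not isolated)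
Conditions: MsCl (2.2 equiv), 2,4,6-collidine, LiCl, DMF, 0 °C
Reagents that add atoms: lithium chloride, [Li+].[Cl-]
Why: In this mesylation/chloride exchange of an allylic alcohol the primary allylic hydroxyl should react far faster than the single hindered, hydrogen-bonded C1' hydroxyl per half, and direct SN2 by chloride avoids allylic transposition and keeps the alkene geometry.

Step 20
Reactants: 30 the bis(allylic chloride) bis(β-hydroxy ketone)
Product: 32 (1R,4Z,8Z,12R)-4,9-bis(chloromethyl)-1,12-bis[(1R,2S,3R)-2-hydroxy-3-(prop-1-en-2-yl)cyclopentyl]dodeca-4,8-diene-1,12-diol, via bis(diethylborinate) chelate 31 (not isolated)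
Conditions: Et2BOMe, THF/MeOH 4:1, −78 °C; NaBH4, −78 °C; AcOH, then MeOH co-evaporation
Reagents that add atoms: none
Why: In this Narasaka–Prasad reduction the C1' oxygen and the ketone oxygen share a diethylboron centre in a six-membered chelate trans-fused to the cyclopentane, and external hydride attacks axially to give the all-equatorial chair, i.e. the 1,3-syn diol with (R)-C2, while the allylic chlorides are inert to borohydride at −78 °C.

Step 21
Reactants: 32 the bis(allylic chloride) tetraol
Product: 33 testudinariol A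
Conditions: NaH, THF (high dilution), 0 °C → rt
Reagents that add atoms: none
Why: In this twofold intramolecular Williamson etherification each C2 alkoxide attacks its own primary allylic chloride in a 6-exo-tet SN2 closure that forms O1–C6 without touching a stereocentre or the alkene geometry, whereas the C1' alkoxide could only form an eight-membered ring.

**Compound list**

1 | diethyl malonate | CCOC(=O)CC(=O)OCC | starting material
2 | 5-bromo-2-methylpent-2-ene | CC(C)=CCCBr | starting material
3 | diethyl 2-(4-methylpent-3-en-1-yl)malonate | CCOC(=O)C(CCC=C(C)C)C(=O)OCC | intermediate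
4 | 2-(4-methylpent-3-en-1-yl)propane-1,3-diol | CC(C)=CCCC(CO)CO | intermediate
5 | (R)-2-(hydroxymethyl)-6-methylhept-5-en-1-yl acetate | CC(C)=CCC[C@H](CO)COC(C)=O | intermediate
6 | (S)-2-formyl-6-methylhept-5-en-1-yl acetate | CC(C)=CCC[C@H](C=O)COC(C)=O | intermediate
7 | propane-1,3-dithiol | SCCCS | starting material
8 | (S)-2-(1,3-dithian-2-yl)-6-methylhept-5-en-1-yl acetate | CC(C)=CCC[C@H](C1SCCCS1)COC(C)=O | intermediate
9 | (S)-2-(1,3-dithian-2-yl)-6-methylhept-5-en-1-ol | CC(C)=CCC[C@H](C1SCCCS1)CO | intermediate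
10 | (S)-2-(1,3-dithian-2-yl)-6-methylhept-5-enal | CC(C)=CCC[C@H](C1SCCCS1)C=O | intermediate
11 | (1S,2S,5R)-2-(1,3-dithian-2-yl)-5-(prop-1-en-2-yl)cyclopentan-1-ol | C=C(C)[C@H]1CC[C@H](C2SCCCS2)[C@H]1O | intermediate
12 | tert-butyl{[(1S,2S,5R)-2-(1,3-dithian-2-yl)-5-(prop-1-en-2-yl)cyclopentyl]oxy}dimethylsilane | C=C(C)[C@H]1CC[C@H](C2SCCCS2)[C@H]1O[Si](C)(C)C(C)(C)C | intermediate
13 | 2-bromoprop-2-en-1-ol | OCC(Br)=C | starting material
14 | [(2-bromoprop-2-en-1-yl)oxy](tert-butyl)dimethylsilane | C=C(Br)CO[Si](C)(C)C(C)(C)C | intermediate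
15 | 2,5-dimethoxytetrahydrofuran | COC1CCC(OC)O1 | starting material
16 | succinaldehyde | O=CCCC=O | intermediate
17 | 3-[(tert-butyldimethylsilyl)oxy]prop-1-en-2-yllithium (not isolated) | [Li]C(=C)CO[Si](C)(C)C(C)(C)C | intermediate
18 | 2,7-bis{[(tert-butyldimethylsilyl)oxy]methyl}octa-1,7-diene-3,6-diol (dl/meso) | C=C(CO[Si](C)(C)C(C)(C)C)C(O)CCC(O)C(=C)CO[Si](C)(C)C(C)(C)C | intermediate
19 | triethyl orthoacetate | CCOC(C)(OCC)OCC | starting material
20 | bis(1-ethoxyvinyl) ether (bis ketene acetal) of 18 (not isolated) | C=C(OCC)OC(CCC(OC(=C)OCC)C(=C)CO[Si](C)(C)C(C)(C)C)C(=C)CO[Si](C)(C)C(C)(C)C | intermediate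
21 | diethyl (4Z,8Z)-4,9-bis{[(tert-butyldimethylsilyl)oxy]methyl}dodeca-4,8-dienedioate | CCOC(=O)CC/C(=C/CC/C=C(/CCC(=O)OCC)CO[Si](C)(C)C(C)(C)C)CO[Si](C)(C)C(C)(C)C | intermediate
22 | (4Z,8Z)-4,9-bis{[(tert-butyldimethylsilyl)oxy]methyl}dodeca-4,8-dienedioic acid | OC(=O)CC/C(=C/CC/C=C(/CCC(=O)O)CO[Si](C)(C)C(C)(C)C)CO[Si](C)(C)C(C)(C)C | intermediate
23 | bis(2-thioxopyridin-1(2H)-yl) ester of 22 (not isolated) | S=C1C=CC=CN1OC(=O)CC/C(=C/CC/C=C(/CCC(=O)ON2C=CC=CC2=S)CO[Si](C)(C)C(C)(C)C)CO[Si](C)(C)C(C)(C)C | intermediate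
24 | (3Z,7Z)-1,10-diiodo-3,8-bis{[(tert-butyldimethylsilyl)oxy]methyl}deca-3,7-diene | ICC/C(=C/CC/C=C(/CCI)CO[Si](C)(C)C(C)(C)C)CO[Si](C)(C)C(C)(C)C | intermediate
25 | 2-lithio derivative of 12 (not isolated) | C=C(C)[C@H]1CC[C@H](C2([Li])SCCCS2)[C@H]1O[Si](C)(C)C(C)(C)C | intermediate
26 | tetrasilylated bis(dithiane), full carbon skeleton | C=C(C)[C@H]1CC[C@H](C2(SCCCS2)CC/C(=C/CC/C=C(/CCC3(SCCCS3)[C@H]4CC[C@H](C(=C)C)[C@@H]4O[Si](C)(C)C(C)(C)C)CO[Si](C)(C)C(C)(C)C)CO[Si](C)(C)C(C)(C)C)[C@H]1O[Si](C)(C)C(C)(C)C | intermediate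
27 | tetraol bis(dithiane) | C=C(C)[C@H]1CC[C@H](C2(SCCCS2)CC/C(=C/CC/C=C(/CCC3(SCCCS3)[C@H]4CC[C@H](C(=C)C)[C@@H]4O)CO)CO)[C@H]1O | intermediate
28 | (4Z,8Z)-1,12-bis[(1S,2S,3R)-2-hydroxy-3-(prop-1-en-2-yl)cyclopentyl]-4,9-bis(hydroxymethyl)dodeca-4,8-diene-1,12-dione | C=C(C)[C@H]1CC[C@H](C(=O)CC/C(=C/CC/C=C(/CCC(=O)[C@H]2CC[C@H](C(=C)C)[C@@H]2O)CO)CO)[C@H]1O | intermediate
29 | bis(allylic mesylate) of 28 (not isolated) | C=C(C)[C@H]1CC[C@H](C(=O)CC/C(=C/CC/C=C(/CCC(=O)[C@H]2CC[C@H](C(=C)C)[C@@H]2O)COS(C)(=O)=O)COS(C)(=O)=O)[C@H]1O | intermediate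
30 | (4Z,8Z)-4,9-bis(chloromethyl)-1,12-bis[(1S,2S,3R)-2-hydroxy-3-(prop-1-en-2-yl)cyclopentyl]dodeca-4,8-diene-1,12-dione | C=C(C)[C@H]1CC[C@H](C(=O)CC/C(=C/CC/C=C(/CCC(=O)[C@H]2CC[C@H](C(=C)C)[C@@H]2O)CCl)CCl)[C@H]1O | intermediate
31 | bis(C1'-O-diethylborinate) of 30, boron chelated by the ketone (not isolated) | C=C(C)[C@H]1CC[C@H](C(=O)CC/C(=C/CC/C=C(/CCC(=O)[C@H]2CC[C@H](C(=C)C)[C@@H]2OB(CC)CC)CCl)CCl)[C@H]1OB(CC)CC | intermediate
32 | (1R,4Z,8Z,12R)-4,9-bis(chloromethyl)-1,12-bis[(1R,2S,3R)-2-hydroxy-3-(prop-1-en-2-yl)cyclopentyl]dodeca-4,8-diene-1,12-diol | C=C(C)[C@H]1CC[C@H]([C@H](O)CC/C(=C/CC/C=C(/CC[C@@H](O)[C@H]2CC[C@H](C(=C)C)[C@@H]2O)CCl)CCl)[C@H]1O | intermediate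
33 | testudinariol A | C=C(C)[C@H]1CC[C@H]([C@H]2CC/C(=C/CC/C=C3/CC[C@H]([C@H]4CC[C@H](C(=C)C)[C@@H]4O)OC3)CO2)[C@H]1O | target

Total step count: 21. Longest linear sequence: 15 (steps 1–9, then 16–21).

**Steps most likely to fail**

Step 16. The hindered α-branched dithiane may be metalated incompletely. The carbanion may also act as a base and strip HI from the homoallylic iodide, or the second alkylation may stall.

Fallback: the same C2–C3 bonds are made with the polarity reversed, setting out from 12 and 24 and rejoining at 28.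
- Alkylative hydrolysis of 12 (MeI, CaCO3, aq. MeCN) gives (1S,2S,3R)-2-(tert-butyldimethylsilyloxy)-3-(prop-1-en-2-yl)cyclopentanecarbaldehyde F1.
- Iodine–lithium exchange on 24 (t-BuLi, Et2O/pentane, −78 °C) gives the 1,10-dilithio diene F2.
- F2 adds to two equivalents of F1 to give the bis(carbinol) F3 as a mixture of C2 epimers.
- Dess–Martin oxidation gives the tetrasilylated diketone F4.
- HF·pyridine in THF removes all four silyl groups to give 28.

Step 8. The α-dithianyl aldehyde may enolise, which would erode enantiopurity or expel thiolate. Sulfur may tie up the Lewis acid, or the facial selectivity of the closure may be poor.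

Fallback: the ring is closed before sulfur is introduced, setting out from 5 and rejoining at 12.
- Acid-catalysed benzylation (4-methoxybenzyl trichloroacetimidate, cat. PPTS, chosen because base would trigger acetyl migration) gives the PMB ether acetate F5.
- Methanolysis gives the alcohol F6, and Dess–Martin oxidation gives the α-(alkoxymethyl) aldehyde F7.
- Me2AlCl-promoted ene closure gives the cyclopentanol F8.
- TBSOTf/2,6-lutidine gives the silyl ether F9, and DDQ in wet CH2Cl2 frees the primary alcohol F10.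
- Dess–Martin oxidation gives the aldehyde F1. Dithioacetalisation with 7 (BF3·OEt2, CH2Cl2, −78 °C) then gives 12.

Step 15. Iodine atoms may catalyse Z/E isomerisation of the trisubstituted alkenes. Chain-carrying radicals may add to the alkenes, and two decarboxylations in one molecule may be inefficient.

Fallback: a purely polar one-carbon degradation, setting out from 21 and rejoining at 24.
- Twofold enolate hydroxylation (KHMDS, then a Davis oxaziridine, −78 °C) gives the bis(α-hydroxy ester) F11.
- LiAlH4 gives the bis(1,2-diol) F12.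
- NaIO4 cleavage gives the β,γ-unsaturated dialdehyde F13, which is reduced at once with NaBH4 to the bis(homoallylic alcohol) F14.
- I2, PPh3 and imidazole convert F14 into 24.

**Further compounds**

F1 | step 16 | (1S,2S,3R)-2-(tert-butyldimethylsilyloxy)-3-(prop-1-en-2-yl)cyclopentanecarbaldehyde | C=C(C)[C@H]1CC[C@H](C=O)[C@H]1O[Si](C)(C)C(C)(C)C
F2 | step 16 | (3Z,7Z)-1,10-dilithio-3,8-bis(tert-butyldimethylsilyloxymethyl)deca-3,7-diene | [Li]CC/C(=C/CC/C=C(/CC[Li])CO[Si](C)(C)C(C)(C)C)CO[Si](C)(C)C(C)(C)C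
F3 | step 16 | tetrasilylated bis(carbinol), C2 epimer mixture, ring centres as in 12 | C=C(C)[C@H]1CC[C@H](C(O)CC/C(=C/CC/C=C(/CCC(O)[C@H]2CC[C@H](C(=C)C)[C@@H]2O[Si](C)(C)C(C)(C)C)CO[Si](C)(C)C(C)(C)C)CO[Si](C)(C)C(C)(C)C)[C@H]1O[Si](C)(C)C(C)(C)C
F4 | step 16 | tetrasilylated diketone (tetra-TBS ether of 28) | C=C(C)[C@H]1CC[C@H](C(=O)CC/C(=C/CC/C=C(/CCC(=O)[C@H]2CC[C@H](C(=C)C)[C@@H]2O[Si](C)(C)C(C)(C)C)CO[Si](C)(C)C(C)(C)C)CO[Si](C)(C)C(C)(C)C)[C@H]1O[Si](C)(C)C(C)(C)C
F5 | step 8 | (R)-2-{[(4-methoxybenzyl)oxy]methyl}-6-methylhept-5-en-1-yl acetate | CC(C)=CCC[C@H](COCc1ccc(OC)cc1)COC(C)=O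
F6 | step 8 | (S)-2-{[(4-methoxybenzyl)oxy]methyl}-6-methylhept-5-en-1-ol | CC(C)=CCC[C@H](COCc1ccc(OC)cc1)CO
F7 | step 8 | (R)-2-{[(4-methoxybenzyl)oxy]methyl}-6-methylhept-5-enal | CC(C)=CCC[C@H](COCc1ccc(OC)cc1)C=O
F8 | step 8 | (1S,2R,5R)-2-{[(4-methoxybenzyl)oxy]methyl}-5-(prop-1-en-2-yl)cyclopentan-1-ol | C=C(C)[C@H]1CC[C@H](COCc2ccc(OC)cc2)[C@H]1O
F9 | step 8 | tert-butyldimethylsilyl ether of F8 | C=C(C)[C@H]1CC[C@H](COCc2ccc(OC)cc2)[C@H]1O[Si](C)(C)C(C)(C)C
F10 | step 8 | [(1R,2S,3R)-2-(tert-butyldimethylsilyloxy)-3-(prop-1-en-2-yl)cyclopentyl]methanol | C=C(C)[C@H]1CC[C@H](CO)[C@H]1O[Si](C)(C)C(C)(C)C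
F11 | step 15 | diethyl (4Z,8Z)-2,11-dihydroxy-4,9-bis(tert-butyldimethylsilyloxymethyl)dodeca-4,8-dienedioate | CCOC(=O)C(O)C/C(=C/CC/C=C(/CC(O)C(=O)OCC)CO[Si](C)(C)C(C)(C)C)CO[Si](C)(C)C(C)(C)C
F12 | step 15 | (4Z,8Z)-4,9-bis(tert-butyldimethylsilyloxymethyl)dodeca-4,8-diene-1,2,11,12-tetraol | OCC(O)C/C(=C/CC/C=C(/CC(O)CO)CO[Si](C)(C)C(C)(C)C)CO[Si](C)(C)C(C)(C)C
F13 | step 15 | (3Z,7Z)-3,8-bis(tert-butyldimethylsilyloxymethyl)deca-3,7-dienedial | O=CC/C(=C/CC/C=C(/CC=O)CO[Si](C)(C)C(C)(C)C)CO[Si](C)(C)C(C)(C)C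
F14 | step 15 | (3Z,7Z)-3,8-bis(tert-butyldimethylsilyloxymethyl)deca-3,7-diene-1,10-diol | OCC/C(=C/CC/C=C(/CCO)CO[Si](C)(C)C(C)(C)C)CO[Si](C)(C)C(C)(C)C
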